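The readings are simulated with made-up constants; scatter was added.

Split the alder run at 6.00 h before you choose between the two flasks below, because the choice hangs on how a rate fades and a single number at the end hides that. In each flask, starting material and partner give target under an initiator, with protic impurity present.

| flask | starting material | partner | protic impurity | initiator | temperature | remark | time |
|---|---|---|---|---|---|---|---|
| larch | 0.17 M | 0.80 equiv | 5.4 mM | 6 mol% | −10 °C | run made earlier |  |
| alder | 0.51 M | 0.80 equiv | 5.4 mM | 6 mol% | 10 °C | run made earlier |  |
| maple | 0.27 M | 0.80 equiv | 3.3 mM | 6 mol% | −10 °C | run made earlier |  |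
| alpha | 0.80 M | 0.800 equiv | 2.50 mM | 6 mol% | −5 °C |  | 12 h |
| eta | 0.27 M | 0.800 equiv | 5.40 mM | 6 mol% | 25 °C |  | 12 h |

- larch (time / h: target / %): 5.00: 0.6; 8.00: 0; 15.0: 1.1; 25.0: 0.9; 30.0: 1.3
- alder (time / h: target / %): 2.00: 3.0; 3.00: 3.1; 5.00: 6.2; 6.00: 6.8; 8.00: 8.3; 10.0: 9.0; 12.0: 10.8
- maple (time / h: target / %): 8.00: 0.5; 15.0: 1.1; 25.0: 1.0; 30.0: 0.7

(readings scatter by 0.5 percentage points)

* which of the two ends with the higher amount of target, in percent of the starting material charged ("neither" if they lie within 2 percentage points) (alpha / eta / neither)
* target at the end, in percent of the starting material charged, alpha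
* target at the end, in percent of the starting material charged, eta

- the analysis behind the earlier runs scatters by 0.5 percentage points, standard deviation
- where the amount of starting material changes, what is given in equivalents or mol% on it follows

Alder gives 6.8% in its first window and 4 percentage points in the equal second one, so each window yields 0.588 of the one before, a pseudo-first-order fade of 0.0884 h⁻¹. I sum that series to its end and get 16.5%: this is the ceiling, the target in percent of starting material charged that I expect from this partner charge once the rate has faded out. It is a loose reading, since it rests on two readings with a scatter of 0.5 points.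

Larch and maple differ in c(starting material), 0.17 M against 0.27 M, and in c(protic impurity), 5.4 mM against 3.3 mM. Yet at 30.0 h they read 1.3% and 0.7%, a gap of 0.6 points on readings that scatter by 0.5 points, so these two runs cannot tell me what either concentration does. I leave both out as an assumption, not as a finding. Early alder against larch gives a gain of 26.2 from −10 °C to 10 °C, but c(starting material) changes between those two runs as well, so this gain carries both changes and I use it as a rough reading. I assume that warming speeds making and fading alike, which leaves the ceiling where it is and changes only how fast a flask gets there.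

Eta then runs 11.6 times faster than alder, and its rate halves in 0.678 h, far shorter than 12 h, so I put eta at the ceiling. Alpha runs at 0.0865 of alder's pace and reaches 1.45%. I would run eta.

The forecast says eta, with 6% for alpha and 13% for eta, which is higher and lower than mine respectively: “Eta is likely higher, but this is uncertain”. The flasks end with 20.2% in eta and 2.16% in alpha.

    initiator → 2 initiating radical (k = 0.230 h⁻¹, Ea = 104 kJ mol⁻¹)
    starting material + initiating radical → capped initiator + first chain carrier (k = 18000 M⁻¹ s⁻¹, Ea = 16.0 kJ mol⁻¹)
    partner + first chain carrier ⇌ target + second chain carrier (K = 0.250, k = 5.40 × 10⁵ M⁻¹ h⁻¹, Ea = 48.0 kJ mol⁻¹, ΔH = −1.00 kJ mol⁻¹)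
    starting material + second chain carrier → released group + first chain carrier (k = 9.60 × 10⁵ M⁻¹ h⁻¹, Ea = 48.0 kJ mol⁻¹)
    2 second chain carrier → ended chains A (k = 1.10 × 10⁶ M⁻¹ s⁻¹, Ea = 18.0 kJ mol⁻¹)
    2 first chain carrier → ended chains B (k = 4.50 × 10⁷ M⁻¹ s⁻¹, Ea = 19.0 kJ mol⁻¹)
    partner + protic impurity → quenched reagent (k = 45.0 M⁻¹ h⁻¹, Ea = 63.0 kJ mol⁻¹)
    partner → decomposed reagent (k = 0.0650 h⁻¹, Ea = 108 kJ mol⁻¹)
    (constants at 25 °C)

Eta already holds 16.6% at 6.00 h, and by 12.0 h its initiator is down to 6.33% of its charge. Left to 120 h, eta stands at 21.8%, against my ceiling of 16.5%. The same ceiling, with the fade slowed by alpha's 0.0865, gives 9.91% for alpha at 120 h, and alpha holds 15.5%.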